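**Retrosynthetic overview**

- The target comes from a bis-silylated ten-membered keto α-methylene-γ-lactone by reagent-controlled ketone reduction, methacryloylation and desilylation.
- The ten-membered ring comes from a three-carbon ring expansion of a cycloheptanone: an allylindium unit, made from a vinyl epoxide, closes a five-membered ring onto the ketone; the cis-fused alkoxide then fragments (Grob, mesylate as nucleofuge) to the ring ketone and the trisubstituted ring alkene, and the freed secondary alkoxide closes the lactone.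
- The vinyl epoxide comes from an allyl side chain by Heck coupling with methyl 2-bromoacrylate and Shi epoxidation (sets the lactone carbinol centre).
- The quaternary carbon and its neighbouring oxygen come from a borylative aldol with formaldehyde and oxidation; the remote CH2OH stereocentre comes from a copper-catalysed asymmetric conjugate addition of a silylmethyl Grignard reagent to a 2-allyl cross-conjugated dienone.
- The dienone comes from cycloheptanone. Ring order: seven-membered carbocycle (bought), transient five-membered ring, ten-membered ring, γ-lactone.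

Assumption 1 (locants): C1 is the ring carbon that carries the methacrylate oxygen; then round the ring C2, C3 (bears C15H2O), C4, C5, C6=C7 (C7 bears C14H2O), C8, C9 (lactone oxygen), C10 (bears C11); C11 (=C13H2) and C12 (C=O) complete the lactone.

Assumption 2 (diastereomers): step 5 is not expected to be selective relative to C3, so 10 to 17 are drawn as one of two C6/C7 arrangements; in both the allyl-derived carbon is cis to the C6 oxygen and both converge to 19 in step 11.

Step 1
Reactants: 1 cycloheptanone
Product: 2 cyclohepta-2,6-dien-1-one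
Conditions: IBX (3 equiv), 4-methoxypyridine N-oxide (3 equiv), DMSO, 25 °C
Reagents that add atoms: none
Why: IBX dehydrogenation of a ketone (oxidation of the enol) on both sides of the symmetrical ring gives the cross-conjugated dienone, and no stereocentre is formed.

Step 2
Reactants: 2 cyclohepta-2,6-dien-1-one
Product: 3 2-iodocyclohepta-2,6-dien-1-one
Conditions: I2 (1.1 equiv), K2CO3, DMAP (20 mol %), THF/H2O 1:1, 25 °C
Reagents that add atoms: iodine, II
Why: Baylis–Hillman-type α-iodination of an enone (conjugate addition of DMAP, iodination, elimination); the two enone halves are equivalent, so one equivalent of iodine gives the mono-iodide.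

Step 3
Reactants: 3 2-iodocyclohepta-2,6-dien-1-one, 4 potassium trifluoro(prop-2-en-1-yl)borate
Product: 5 2-allylcyclohepta-2,6-dien-1-one
Conditions: Pd(OAc)2 (3 mol %), 1,1'-bis(di-tert-butylphosphino)ferrocene (4 mol %), K2CO3 (3 equiv), THF/H2O 10:1, 40 °C
Reagents that add atoms: none
Why: Suzuki–Miyaura coupling of the α-iodoenone, which adds readily to zerovalent palladium, places C8–C10 on the future C7.

Step 4
Reactants: 5 2-allylcyclohepta-2,6-dien-1-one, 6 (chloromethyl)ethoxydimethylsilane
Product: 8 (6R)-2-allyl-6-[(ethoxydimethylsilyl)methyl]cyclohept-2-en-1-one, via Grignard reagent 7 (not isolated)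
Conditions: 6, Mg, THF, 40 °C; then CuBr·SMe2 (5 mol %), 1-[2-(diphenylphosphino)ferrocenyl]ethyldicyclohexylphosphine (Josiphos, 6 mol %; the ligand antipode that gives 6R), 5, t-BuOMe, −75 °C; aq NH4Cl
Reagents that add atoms: none
Why: Copper-catalysed asymmetric conjugate addition of a Grignard reagent puts the silylmethyl group (a masked CH2OH) on the unsubstituted enone only, the α-allyl enone being hindered, and the chiral diphosphine–copper complex sets C3 (6R here).

Step 5
Reactants: 8 (6R)-2-allyl-6-[(ethoxydimethylsilyl)methyl]cyclohept-2-en-1-one, 9 formaldehyde (monomer from cracked paraformaldehyde)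
Product: 10 (2R,3R,6R)-2-allyl-6-[(ethoxydimethylsilyl)methyl]-2-(hydroxymethyl)-3-(4,4,5,5-tetramethyl-1,3,2-dioxaborolan-2-yl)cycloheptan-1-one
Conditions: B2pin2 (1.2 equiv), CuCl (10 mol %), Xantphos (10 mol %), NaOtBu (20 mol %), THF, 0 °C; then 9 in THF, −40 to 0 °C; aq NH4Cl
Reagents that add atoms: bis(pinacolato)diboron, CC1(C)OB(OC1(C)C)B1OC(C)(C)C(C)(C)O1
Why: Copper-catalysed conjugate borylation with aldol capture (borylative aldol) puts boron on C6, and the copper enolate takes formaldehyde at C7 from the face opposite the new C–B bond, so CH2OH ends trans and the allyl group cis to boron.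

Step 6
Reactants: 10 the β-boryl aldol
Product: 11 (2S,3R,6R)-2-allyl-3-hydroxy-2,6-bis(hydroxymethyl)cycloheptan-1-one
Conditions: H2O2 (30 % aq), KF, KHCO3, THF/MeOH, 0 to 25 °C
Reagents that add atoms: hydrogen peroxide, OO
Why: Tamao-type oxidation with buffered peroxide turns the C–B bond into C6–OH with retention and the alkoxysilane C–Si bond into the C15 alcohol in one operation.

Step 7
Reactants: 11 the triol
Product: 12 (2S,3R,6R)-2-allyl-2,6-bis[(tert-butyldimethylsilyloxy)methyl]-3-hydroxycycloheptan-1-one
Conditions: TBSCl (2.2 equiv), imidazole, DMF, 0 °C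
Reagents that add atoms: tert-butyldimethylsilyl chloride, CC(C)(C)[Si](C)(C)Cl
Why: Silylation takes the two primary alcohols only, because the secondary C6 hydroxyl sits next to the quaternary carbon.

Step 8
Reactants: 12 the bis-silyl ether
Product: 13 (1R,2S,5R)-2-allyl-2,5-bis[(tert-butyldimethylsilyloxy)methyl]-3-oxocycloheptyl methanesulfonate
Conditions: MsCl, Et3N, CH2Cl2, 0 °C
Reagents that add atoms: methanesulfonyl chloride, CS(Cl)(=O)=O
Why: Mesylation through the sulfene tolerates the hindered alcohol and makes the C6 oxygen the nucleofuge for the later fragmentation, with retention at C6.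

Step 9
Reactants: 13 the keto mesylate, 14 methyl 2-bromoprop-2-enoate
Product: 15 (1R,2S,5R)-2,5-bis[(tert-butyldimethylsilyloxy)methyl]-2-[(2E)-4-(methoxycarbonyl)penta-2,4-dien-1-yl]-3-oxocycloheptyl methanesulfonate
Conditions: 14 (1.5 equiv), Pd(OAc)2 (5 mol %), Bu4NCl, NaHCO3, DMF, 50 °C
Reagents that add atoms: none
Why: Heck reaction: the alkenylpalladium species from the bromoacrylate adds to the terminal alkene at C10 and β-hydride elimination gives the conjugated E-diene.

Step 10
Reactants: 15 the diene ester
Product: 16 (1R,2S,5R)-2,5-bis[(tert-butyldimethylsilyloxy)methyl]-2-{[(2R,3R)-3-(3-methoxy-3-oxoprop-1-en-2-yl)oxiran-2-yl]methyl}-3-oxocycloheptyl methanesulfonate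
Conditions: D-fructose-derived Shi ketone (30 mol %), KHSO5 (as 2KHSO5·KHSO4·K2SO4), K2CO3, Bu4NHSO4 (cat.), MeCN/dimethoxymethane/aq borate buffer, 0 °C
Reagents that add atoms: potassium peroxymonosulfate, OOS(=O)(=O)[O-].[K+]
Why: Shi asymmetric epoxidation: the chiral dioxirane attacks the electron-richer trans C9=C10 bond (the acrylate alkene is electron-poor) through the spiro transition state and sets C9 as R.

Step 11
Reactants: 16 the vinyl epoxide
Product: 19 (3R,9R,10S)-ten-membered keto α-methylene lactone bis-TBS ether, via bicyclic diol mesylate 17 (not isolated), via seco hydroxy ester 18 (not isolated)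
Conditions: Pd(PPh3)4 (5 mol %), InI (1.5 equiv), THF/DMF 4:1, 25 °C then 50 °C; aq NH4Cl; PPTS (cat.), CH2Cl2, 25 °C
Reagents that add atoms: none
Why: Proposed new method: zerovalent palladium ionises the vinyl epoxide to a 2-(methoxycarbonyl)allyl complex carrying the C9 alkoxide, InI reduces it to an allylindium unit that adds through C10 to the neighbouring ketone (five-membered ring closure, with C11 placed trans to the C9 oxygen by allylic strain), the cis-fused tertiary alkoxide then undergoes Grob fragmentation antiperiplanar to the C6 mesylate to give the ten-membered ring with the C1 ketone and the C6=C7 alkene (C5 and C8 cis because the allyl-derived carbon was cis to the mesylate), and the C9 hydroxyl lactonises; the closest known reactions are the palladium/InI umpolung allylation of carbonyl compounds with vinyl epoxides and the tandem SmI2 Barbier cyclisation/Grob fragmentation ring expansion of keto mesylates.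

Step 12
Reactants: 19 the keto lactone
Product: 20 (1R,3R,9R,10R)-hydroxy lactone bis-TBS ether
Conditions: (S)-2-methyl-CBS-oxazaborolidine (0.3 equiv), catecholborane (1.5 equiv), toluene, −60 °C; MeOH
Reagents that add atoms: none
Why: Corey–Bakshi–Shibata reduction: the oxazaborolidine tells the branched C10 side from the C2 methylene side and delivers hydride to give the 1R alcohol (reagent control), and catecholborane leaves the alkenes alone.

Step 13
Reactants: 20 the hydroxy lactone, 21 methacryloyl chloride
Product: 22 (1R,3R,9R,10R)-methacrylate bis-TBS ether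
Conditions: 21 (1.5 equiv), Et3N, DMAP (cat.), CH2Cl2, 0 °C
Reagents that add atoms: none
Why: DMAP-catalysed acylation with the acid chloride reaches only C1–OH, since both primary hydroxyls are still silylated.

Step 14
Reactants: 22 the methacrylate bis-TBS ether
Product: 23 CNP0303865.1 (target)
Conditions: HF·pyridine, THF/pyridine, 0 to 25 °C
Reagents that add atoms: none
Why: Fluoride cleavage of both silyl ethers under buffered, mildly acidic conditions spares the methacrylate, the lactone and the allylic alcohol.

**Compound list**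

1 | cycloheptanone | O=C1CCCCCC1 | starting material
2 | cyclohepta-2,6-dien-1-one | O=C1C=CCCC=C1 | intermediate
3 | 2-iodocyclohepta-2,6-dien-1-one | O=C1C=CCCC=C1I | intermediate
4 | potassium trifluoro(prop-2-en-1-yl)borate | C=CC[B-](F)(F)F.[K+] | starting material
5 | 2-allylcyclohepta-2,6-dien-1-one | O=C1C=CCCC=C1CC=C | intermediate
6 | (chloromethyl)ethoxydimethylsilane | CCO[Si](C)(C)CCl | starting material
7 | [(ethoxydimethylsilyl)methyl]magnesium chloride | CCO[Si](C)(C)C[Mg]Cl | intermediate
8 | (6R)-2-allyl-6-[(ethoxydimethylsilyl)methyl]cyclohept-2-en-1-one | O=C1C[C@H](C[Si](C)(C)OCC)CCC=C1CC=C | intermediate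
9 | formaldehyde | C=O | starting material
10 | (2R,3R,6R)-2-allyl-6-[(ethoxydimethylsilyl)methyl]-2-(hydroxymethyl)-3-(4,4,5,5-tetramethyl-1,3,2-dioxaborolan-2-yl)cycloheptan-1-one (allyl cis to boron) | O=C1C[C@H](C[Si](C)(C)OCC)CC[C@@H](B2OC(C)(C)C(C)(C)O2)[C@@]1(CO)CC=C | intermediate
11 | (2S,3R,6R)-2-allyl-3-hydroxy-2,6-bis(hydroxymethyl)cycloheptan-1-one (allyl cis to 3-OH) | O=C1C[C@H](CO)CC[C@@H](O)[C@@]1(CO)CC=C | intermediate
12 | (2S,3R,6R)-2-allyl-2,6-bis[(tert-butyldimethylsilyloxy)methyl]-3-hydroxycycloheptan-1-one | O=C1C[C@H](CO[Si](C)(C)C(C)(C)C)CC[C@@H](O)[C@@]1(CO[Si](C)(C)C(C)(C)C)CC=C | intermediate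
13 | (1R,2S,5R)-2-allyl-2,5-bis[(tert-butyldimethylsilyloxy)methyl]-3-oxocycloheptyl methanesulfonate | O=C1C[C@H](CO[Si](C)(C)C(C)(C)C)CC[C@@H](OS(C)(=O)=O)[C@@]1(CO[Si](C)(C)C(C)(C)C)CC=C | intermediate
14 | methyl 2-bromoprop-2-enoate | C=C(Br)C(=O)OC | starting material
15 | (1R,2S,5R)-2,5-bis[(tert-butyldimethylsilyloxy)methyl]-2-[(2E)-4-(methoxycarbonyl)penta-2,4-dien-1-yl]-3-oxocycloheptyl methanesulfonate | O=C1C[C@H](CO[Si](C)(C)C(C)(C)C)CC[C@@H](OS(C)(=O)=O)[C@@]1(CO[Si](C)(C)C(C)(C)C)C/C=C/C(=C)C(=O)OC | intermediate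
16 | (1R,2S,5R)-2,5-bis[(tert-butyldimethylsilyloxy)methyl]-2-{[(2R,3R)-3-(3-methoxy-3-oxoprop-1-en-2-yl)oxiran-2-yl]methyl}-3-oxocycloheptyl methanesulfonate | O=C1C[C@H](CO[Si](C)(C)C(C)(C)C)CC[C@@H](OS(C)(=O)=O)[C@@]1(CO[Si](C)(C)C(C)(C)C)C[C@H]2O[C@@H]2C(=C)C(=O)OC | intermediate
17 | bicyclic diol mesylate: five-membered ring C1,C7,C8,C9,C10 cis-fused to the seven-membered ring C1–C7; OH on C1 and C9; methyl acrylate unit on C10 trans to the C9 hydroxyl; mesylate on C6; CH2OTBS on C3 and C7; 1S,3R,6R,7S,9R,10S | O[C@]12C[C@H](CO[Si](C)(C)C(C)(C)C)CC[C@@H](OS(C)(=O)=O)[C@@]1(CO[Si](C)(C)C(C)(C)C)C[C@@H](O)[C@@H]2C(=C)C(=O)OC | intermediate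
18 | seco hydroxy ester: ten-membered C1 ketone with 6E alkene (C5 and C8 cis), C9 hydroxyl, methyl acrylate unit on C10, CH2OTBS on C3 and C7; 3R,9R,10S | O=C1C[C@H](CO[Si](C)(C)C(C)(C)C)CC/C=C(/CO[Si](C)(C)C(C)(C)C)C[C@@H](O)[C@@H]1C(=C)C(=O)OC | intermediate
19 | ten-membered keto α-methylene-γ-lactone: C1 ketone, 6E alkene, lactone oxygen on C9 trans to C11 on C10, CH2OTBS on C3 and C7; 3R,9R,10S | O=C1C[C@H](CO[Si](C)(C)C(C)(C)C)CC/C=C(/CO[Si](C)(C)C(C)(C)C)C[C@H]2OC(=O)C(=C)[C@H]12 | intermediate
20 | 1-hydroxy analogue of 19 (OH cis to C11, trans to the lactone oxygen); 1R,3R,9R,10R | O[C@@H]1C[C@H](CO[Si](C)(C)C(C)(C)C)CC/C=C(/CO[Si](C)(C)C(C)(C)C)C[C@H]2OC(=O)C(=C)[C@H]12 | intermediate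
21 | methacryloyl chloride | C=C(C)C(Cl)=O | starting material
22 | methacrylate of 20 (the target with both primary hydroxyls as TBS ethers); 1R,3R,9R,10R | C=C(C)C(=O)O[C@@H]1C[C@H](CO[Si](C)(C)C(C)(C)C)CC/C=C(/CO[Si](C)(C)C(C)(C)C)C[C@H]2OC(=O)C(=C)[C@H]12 | intermediate
23 | CNP0303865.1: (1R,3R,9R,10R,6E)-3,7-bis(hydroxymethyl)-11(13)-methylene-9,12-olide of cyclodec-6-ene, 1-methacrylate | C=C(C)C(=O)O[C@@H]1C[C@H](CO)CC/C=C(/CO)C[C@H]2OC(=O)C(=C)[C@H]12 | target

**Step count**

Total steps: 14. Longest linear sequence: 14 steps, from cycloheptanone 1.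

**Steps most likely to fail, with fallbacks**

Step 11 (the proposed new ring expansion). The allylindium unit may be protonated or may eliminate back to diene 15; the indium alkoxide may be too weakly basic to fragment; or the C1 alkoxide may lactonise before it fragments. The fallback uses known reactions one at a time and sets out from 16. MgBr2·OEt2 in ether opens the vinyl epoxide in the SN2' sense to the allylic bromide bromohydrin F3. Zn dust in THF/aq NH4Cl (Barbier allylation of the ketone) then gives the bicyclic diol mesylate 17, now isolated. KOtBu in THF at 0 °C effects the Grob (Wharton) fragmentation to 18, and PPTS closes the lactone, so the route is rejoined at 19.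

Step 5 (borylative aldol building the quaternary C7). The tetrasubstituted copper enolate may be protonated instead of taking formaldehyde, or the product may lose formaldehyde by retro-aldol. The fallback sets out from 8. Nucleophilic epoxidation with tBuOOH/DBU gives the epoxy ketone F1. SmI2 in THF at −78 °C cleaves the Cα–O bond, and the samarium enolate is trapped with formaldehyde 9 anti to the C6 oxygen to give the diol silane F2. Tamao oxidation (H2O2, KF, KHCO3) then gives triol 11, where the route is rejoined.

Step 12 (reduction of a flexible ten-membered ketone). Substrate bias may override the oxazaborolidine and give the 1S alcohol. The fallback sets out from 19. Luche reduction (NaBH4, CeCl3·7H2O, MeOH, −78 °C) gives the epimeric alcohol F4 if substrate control favours it. Mitsunobu esterification with methacrylic acid (PPh3, DIAD) then inverts C1 and gives 22 directly, where the route is rejoined.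

Further compounds
F1 | step 5 | (2R,3R,6R)-2-allyl-2,3-epoxy-6-[(ethoxydimethylsilyl)methyl]cycloheptan-1-one | O=C1C[C@H](C[Si](C)(C)OCC)CC[C@H]2O[C@@]12CC=C
F2 | step 5 | (2S,3R,6R)-2-allyl-6-[(ethoxydimethylsilyl)methyl]-3-hydroxy-2-(hydroxymethyl)cycloheptan-1-one | O=C1C[C@H](C[Si](C)(C)OCC)CC[C@@H](O)[C@@]1(CO)CC=C
F3 | step 11 | (1R,2S,5R)-2-[(2R,3Z)-4-(bromomethyl)-2-hydroxy-5-methoxy-5-oxopent-3-en-1-yl]-2,5-bis[(tert-butyldimethylsilyloxy)methyl]-3-oxocycloheptyl methanesulfonate | O=C1C[C@H](CO[Si](C)(C)C(C)(C)C)CC[C@@H](OS(C)(=O)=O)[C@@]1(CO[Si](C)(C)C(C)(C)C)C[C@@H](O)/C=C(\CBr)C(=O)OC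
F4 | step 12 | C1 epimer of 20 (1S,3R,9R,10R) | O[C@H]1C[C@H](CO[Si](C)(C)C(C)(C)C)CC/C=C(/CO[Si](C)(C)C(C)(C)C)C[C@H]2OC(=O)C(=C)[C@H]12
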